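## Structural features

The target is (2S,3R,6S,9R,10S)-10-bromo-2-chloro-3,11,11-trimethyl-7-methylidenespiro[5.5]undecane-3,9-diol, a chamigrane in which two cyclohexane rings share only the quaternary carbon C6. Ring A (C6–C7–C8–C9–C10–C11) carries the exocyclic C7=C14 methylene, a secondary alcohol at C9, a secondary bromide at C10 and the gem-dimethyl carbon C11, so C6 and C11 are two fully substituted neighbours. Ring B (C6–C1–C2–C3–C4–C5) carries a secondary chloride at C2 beside the tertiary methyl carbinol C3. The stereocentres form two adjacent pairs: C2/C3 (Cl and OH cis, Cl and CH3 both equatorial) and C9/C10 (Br and OH cis, Br equatorial, OH axial). The pairs are linked only through C6, which is stereogenic solely because C1 (next to CHCl) differs from C5. Fragile points are the homoallylic alcohol (its ketone precursor is a β,γ-unsaturated ketone that conjugates easily), the two cis-halohydrins (semipinacol shift with base, ionisation with acid) and the epimerisable α-halo ketone stages. The real difficulties are the C6–C11 bond between two quaternary carbons and the relay between the two pairs: in its chair (C11 equatorial, C7 axial) ring B presents C1 and C5 to ring A as almost equivalent arms, so C9/C10 cannot be set by substrate control. The key step uses the fact that chlorine sits on C2, between C1 and the oxygenated C3, which is the pattern left when a dichlorocarbene carbon is inserted into the enol ether bond of a five-membered silyl enol ether spiro-fused at C6.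

## Logic of the disconnections

28 ⇐ 27. The C9–H bond is cut. A bulky hydride on the C9 ketone gives the axial alcohol cis to the equatorial bromine. This reduces the problem to one ring A stereocentre (C10), and the forward step must not move the β,γ double bond.

27 ⇐ 26. The C8–H bond is cut and a C14–Si bond is added. The exocyclic alkene is placed regiospecifically by desilylative, deconjugative protonation of a γ-silyl enone, which avoids any base strong enough to touch C10–H. The forward step needs kinetic protonation at C8 and not at C14.

26 ⇐ 25 ⇐ 24. This is a redox pair at C9. In 24 only C10 can epimerise (C8 is sp2), so a catalyst-controlled dynamic reduction selects one C10 epimer; re-oxidation then gives 26 as a single epimer. This is the reagent-controlled event that the near-equivalent C1 and C5 arms make necessary.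

24 ⇐ 21. The C10–Br bond is cut. Bromination of the kinetic C9–C10 enolate of the enone is regiospecific because C8 is vinylic.

21 ⇐ 19. The C7–C14 bond is cut and C9 is returned to its enol ether. A 1,2-addition to the vinylogous ester with 1,3-carbonyl transposition installs C14 with its silicon and unmasks the C9 ketone in one operation. The hindered C7 carbonyl demands a non-basic, strongly nucleophilic reagent.

19 ⇐ 18. The C3–CH3 bond is cut. Methyl addition to the α-chloro ketone sets C3, and C7 is protected by being a vinylogous ester carbonyl.

18 ⇐ 15. Four C–H bonds are cut. Both ring B alkenes of the dienone are reduced with the chlorine kept, and C2 is set by equilibration relative to C6.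

15 ⇐ 12 + 13. The C1–C2 and C2–C3 bonds are cut (key step). Removing the carbene carbon contracts ring B to a silyloxycyclopentadiene. The chlorine and the C2/C3 adjacency come from the reagent, and C6 must already be configured.

12 ⇐ 11. The O–Si bond is cut. The only enolisable position of the cyclopentenone is C1, so the dienol ether is regiodefined.

11 ⇐ 9 (through 10). The C4=C5 bond is cut. An aldol condensation of a methyl ketone onto a neopentyl aldehyde closes the five-membered ring, and both carbonyl partners hang on C6.

9 ⇐ 8 ⇐ 7. These are functional-group changes: an allyl group serves as the masked acetonyl unit (C1, C3, C4) and a benzyloxymethyl group as the masked formyl carbon (C5).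

7 ⇐ 6. The C6–C1 bond is cut. A catalytic enantioselective allylation of a fully substituted enolate creates the quaternary stereocentre next to C11, the only absolute stereocontrol needed before the key step.

6 ⇐ 4 + 5, 4 ⇐ 2 + 3, 2 ⇐ 1. The C6–C5 bond and the enol carbonate are cut back to the isobutyl enol ether of dimedone, which supplies ring A with C7 and C9 differentiated and C11 in place.

## Other disconnections considered

Alternative 1: The cut is the C6–C11 bond. In the forward step a Lewis acid in a fluorinated alcohol ionises the tertiary C11 hydroxyl of the open-chain allylsilane A2 with bromine participation. C6 of the tetrasubstituted alkene opens the bromonium ion at C11, and loss of silicon from the β-silyl cation leaves the C7=C14 methylene of A1.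
- In favour: it makes the bond between the two quaternary carbons directly and delivers ring A with bromine, oxygen and methylene in their final form, with C9/C10 carried in from an acyclic bromohydrin. On ring A it is the better plan, since the chosen route spends six steps there.
- Against: ring B of A1 is a symmetrical ketal, so C6 is not yet stereogenic. C2 would have to be chlorinated in preference to C4 under the influence of remote centres only, which is the same relay problem in reverse and without an obvious catalyst handle. The cation could also lose a proton, shift, or be protodesilylated before closure.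
- Comparison: the mechanism is cationic, against a carbene addition with electrocyclic opening. On step count to the skeleton it is equal or better. On the C6/C2/C3 relationship the chosen plan is stronger, because there the reagent carbon defines C2 and the preset C6 defines the rest.

Alternative 2: The cut is the C6–C1 bond. In the forward step KN(SiMe3)2 forms the α′-enolate of the tosylate A4 and a 6-exo-tet alkylation closes ring B to A3.
- In favour: C3 comes from the chiral pool and C2 from stereospecific chemistry in the chain, so the facial selectivity of a methyl addition is not needed; on that point it is better. C6 is set by substrate control in a chair transition state. A3 is the triethylsilyl ether of 19, so the endgame is identical (equal).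
- Against: the SN2 closure must form a quaternary carbon next to CMe2 at a primary carbon that is β to chlorine, which is slow and open to elimination. The α′-enolate of a hindered, α′-substituted vinylogous ester competes with the γ-dienolate. The sense and degree of induction at C6 are not secured.
- Comparison: it is an anionic closure where the chosen plan uses ring enlargement. The step count to the common intermediate is comparable. The chosen plan sets C6 with a catalyst in a reaction class suited to vicinal quaternary centres and does not need the difficult alkylation.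

Alternative 3: The cut is the C7–C8 bond, after cleavage of C7–C10 in the spirocyclobutanone A6. In the forward step methoxide adds to the strained ring carbonyl, retro-Claisen cleavage releases the acetyl-stabilised carbanion, and the methyl ketone enolate closes on the new ester to give the dione A5.
- In favour: the whole carbon skeleton of ring A, with both quaternary carbons, comes from cheap materials in few robust, strain-driven steps. For building the C6–C11 array it is better than the chosen plan. A5 would enter the same enol ether chemistry as 2 (equal on the ring A endgame).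
- Against: A5 is achiral, with C6 non-stereogenic and ring B symmetrical. All five stereocentres remain, and ring B must be desymmetrised enantioselectively, with C6 defined only indirectly.
- Comparison: it solves constitution, not configuration. Its step economy is better up to A5 and unknown beyond. The chosen plan fixes C6 early and lets the key step place chlorine on the correct arm.

Key step: step 9

Remarks on the chemistry.
- Atom labels C1–C14 are those of the target skeleton.
- The dienol ether is used as its tert-butyldimethylsilyl ether, which is more stable to alkoxide and isolation than the trimethylsilyl ether.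
- The configurations of 12 and 15 were checked against the target: the spatial arrangement at C6 is the same, and only the CIP label changes (R in 12 and 15, S in 28).
- A shorter late sequence (C10 bromination, C7 methylenation, enol ether hydrolysis, dynamic reduction of the β,γ-unsaturated bromo ketone) was rejected. Hydrolysis of a 1-alkoxy-1,3-diene protonates at C14 and gives the conjugated 7-methyl enone, and C10 of a β,γ-unsaturated bromo ketone cannot be epimerised without enolising C8 and moving the alkene.
- The senses of induction in steps 4 and 14 are assigned by analogy with simple cyclic ketones. If either proves opposite, the enantiomeric ligand is used.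

## Route

Step 1
Reactants: 1 dimedone
Product: 2 5,5-dimethyl-3-(2-methylpropoxy)cyclohex-2-en-1-one
Conditions: 2-methylpropan-1-ol, TsOH (cat.), PhMe, reflux, Dean–Stark
Reagents that add atoms: 2-methylpropan-1-ol, CC(C)CO
Why: Acid-catalysed enol etherification of a cyclic 1,3-dione with azeotropic removal of water; the dione is symmetrical, so only one enol ether can form.

Step 2
Reactants: 2 5,5-dimethyl-3-(2-methylpropoxy)cyclohex-2-en-1-one; 3 benzyl chloromethyl ether
Product: 4 rac-6-[(benzyloxy)methyl]-5,5-dimethyl-3-(2-methylpropoxy)cyclohex-2-en-1-one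
Conditions: LiN(iPr)2, THF, −78 °C; then 3, −78 → 0 °C
Reagents that add atoms: none
Why: Kinetic α′-deprotonation of the vinylogous ester (Stork–Danheiser alkylation) gives the cross-conjugated enolate at the carbon next to CMe2 (the future C6), which the reactive α-chloro ether alkylates; the new centre is racemic and is erased in step 3.

Step 3
Reactants: 4 rac-6-[(benzyloxy)methyl]-5,5-dimethyl-3-(2-methylpropoxy)cyclohex-2-en-1-one; 5 allyl chloroformate
Product: 6 allyl 2-[(benzyloxy)methyl]-3,3-dimethyl-5-(2-methylpropoxy)cyclohexa-1,5-dien-1-yl carbonate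
Conditions: LiN(iPr)2, TMEDA, THF, −78 °C; then 5, −78 °C
Reagents that add atoms: none
Why: A second kinetic α′-deprotonation gives the tetrasubstituted enolate, which the hard chloroformate acylates on oxygen (enol carbonate formation); the low temperature keeps the enolate from equilibrating to the extended γ-dienolate.

Step 4
Reactants: 6 allyl 2-[(benzyloxy)methyl]-3,3-dimethyl-5-(2-methylpropoxy)cyclohexa-1,5-dien-1-yl carbonate
Product: 7 (6R)-6-[(benzyloxy)methyl]-5,5-dimethyl-3-(2-methylpropoxy)-6-(prop-2-en-1-yl)cyclohex-2-en-1-one
Conditions: Pd2(dba)3 (2.5 mol%), (S)-(CF3)3-t-BuPHOX (6 mol%), PhMe, 30 °C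
Reagents that add atoms: none
Why: Decarboxylative asymmetric allylic alkylation: zerovalent palladium ionises the allyl carbonate, CO2 is lost and the chiral Pd(allyl) enolate pair recombines at C6, the electron-poor PHOX ligand being the one suited to hindered, fully substituted enolates. By analogy with cyclic ketone enolates the (S)-ligand delivers allyl to the face on which C7(O), C11 and the exocyclic CH2OBn run clockwise, which gives 6R; an alkoxide is a poor leaving group, so β-elimination from the enolate should not compete.

Step 5
Reactants: 7 (6R)-6-[(benzyloxy)methyl]-5,5-dimethyl-3-(2-methylpropoxy)-6-(prop-2-en-1-yl)cyclohex-2-en-1-one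
Product: 8 (6R)-6-[(benzyloxy)methyl]-5,5-dimethyl-3-(2-methylpropoxy)-6-(2-oxopropyl)cyclohex-2-en-1-one
Conditions: PdCl2 (10 mol%), CuCl, O2 (1 atm), DMF/H2O, 25 °C
Reagents that add atoms: water, O
Why: Tsuji–Wacker oxidation of the terminal alkene; Markovnikov hydroxypalladation gives the methyl ketone, and the trisubstituted push–pull enol ether is not oxidised.

Step 6
Reactants: 8 (6R)-6-[(benzyloxy)methyl]-5,5-dimethyl-3-(2-methylpropoxy)-6-(2-oxopropyl)cyclohex-2-en-1-one
Product: 9 (6R)-6-(hydroxymethyl)-5,5-dimethyl-3-(2-methylpropoxy)-6-(2-oxopropyl)cyclohex-2-en-1-one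
Conditions: H2 (1 atm), Pd/C, EtOAc, 25 °C
Reagents that add atoms: none
Why: Hydrogenolysis of the benzyl ether; the enol ether double bond and the ketones are inert under these mild conditions, and the step follows the Wacker oxidation so that no alkene is lost.

Step 7
Reactants: 9 (6R)-6-(hydroxymethyl)-5,5-dimethyl-3-(2-methylpropoxy)-6-(2-oxopropyl)cyclohex-2-en-1-one
Product: 11 (5S)-10,10-dimethyl-8-(2-methylpropoxy)spiro[4.5]deca-3,7-diene-2,6-dione, via keto aldehyde 10 (not isolated)
Conditions: Dess–Martin periodinane, NaHCO3, CH2Cl2, 0 → 25 °C; then Bn2NH·CF3CO2H, PhMe, 50 °C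
Reagents that add atoms: none
Why: Dess–Martin oxidation gives the non-enolisable neopentyl aldehyde 10, which is not stored because hydroxide or alkoxide would deformylate it (retro-Claisen). The amine salt then effects the intramolecular aldol condensation (the CH3 of the methyl ketone closes the five-membered ring; its CH2 cannot), giving the cyclopentenone C6–C5H=C4H–C3(=O)–C1H2.

Step 8
Reactants: 11 (5S)-10,10-dimethyl-8-(2-methylpropoxy)spiro[4.5]deca-3,7-diene-2,6-dione
Product: 12 (5R)-2-[(tert-butyldimethylsilyl)oxy]-10,10-dimethyl-8-(2-methylpropoxy)spiro[4.5]deca-1,3,7-trien-6-one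
Conditions: LiN(SiMe3)2, THF, −78 °C; then tBuMe2SiOTf, −78 °C
Reagents that add atoms: tert-butyldimethylsilyl trifluoromethanesulfonate, CC(C)(C)[Si](C)(C)OS(=O)(=O)C(F)(F)F
Why: Kinetic deprotonation at C1, the only α-CH2 of the cyclopentenone (the γ position is the quaternary C6), and O-silylation of the cross-conjugated enolate give the 2-silyloxycyclopentadiene; the ring A γ-protons are several pK units less acidic.

Step 9
Reactants: 12 (5R)-2-[(tert-butyldimethylsilyl)oxy]-10,10-dimethyl-8-(2-methylpropoxy)spiro[4.5]deca-1,3,7-trien-6-one; 13 chloroform
Product: 15 (6R)-2-chloro-11,11-dimethyl-9-(2-methylpropoxy)spiro[5.5]undeca-1,4,8-triene-3,7-dione, via dichlorocyclopropane adduct 14 (not isolated)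
Conditions: 13 (5 equiv), KOtBu (added in portions), pentane/PhMe, −30 → 0 °C
Reagents that add atoms: none
Why: Chloroform and KOtBu give :CCl2, an electrophilic singlet carbene that adds in a concerted [2+1] fashion to the most electron-rich double bond, the C1=C3 silyl enol ether, to give the 6,6-dichloro-1-silyloxybicyclo[3.1.0]hex-2-ene 14. Ionisation of the endo C–Cl bond is concerted with disrotatory opening of the cyclopropane (cyclopropyl-to-allyl cation opening) and is pushed by the silyloxy lone pair; the internal C1–C3 bond breaks, the 2-chloro siloxyallyl cation gives up its silyl group to chloride, and the six-membered 2-chloro enone with the C4=C5 bond retained results. The closest known reaction type is the dihalocarbene ring expansion of cyclic silyl enol ethers to 2-halo enones one carbon larger, and of cyclopentadienes to halobenzenes. Ring B is therefore closed by enlargement of the five-membered ring (insertion of C2 between C1 and C3) and not by a cyclisation; the three-membered ring is only transient. No stereocentre is created: C1 and C3 of 14 become sp2 again, C6 has no α-hydrogen and keeps its configuration, and its spiro substitution blocks aromatisation. The step needs chemoselectivity for C1=C3 over C4=C5 and over the push–pull C8=C9 bond, which the oxygen donor on C3 secures; the carbene is generated cold in a hydrocarbon so that the alkoxide is consumed by chloroform and not by the silyl ether or the C7 carbonyl, and so that the acyl-substituted cyclopentadiene cannot rearrange by a sigmatropic shift.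

Step 10
Reactants: 15 (6R)-2-chloro-11,11-dimethyl-9-(2-methylpropoxy)spiro[5.5]undeca-1,4,8-triene-3,7-dione
Product: 18 (2S,6R)-2-chloro-11,11-dimethyl-9-(2-methylpropoxy)spiro[5.5]undec-8-ene-3,7-dione, via chloro enone 16 (not isolated), via triethylsilyl enol ether 17 (not isolated)
Conditions: RhCl(PPh3)3 (5 mol%), H2 (1 atm), PhH, 25 °C; then Et3SiH, 50 °C; then Bu4NF, AcOH, THF, 0 °C; Et3N (cat.), MeCN, 25 °C
Reagents that add atoms: none
Why: RhCl(PPh3)3 hydrogenates only the unhindered disubstituted C4=C5 bond of the cross-conjugated dienone; the same catalyst then effects 1,4-hydrosilylation of the remaining 2-chloro enone, so the α-chloro ketone is never exposed to a hydride source, and buffered fluoride releases the ketone. C2 is set under thermodynamic control: with C11 equatorial and the flatter C7 carbonyl axial on ring B, chlorine is equatorial only in the 2S epimer (cis to C11), the other epimer requiring a syn-axial Cl/C7 contact.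

Step 11
Reactants: 18 (2S,6R)-2-chloro-11,11-dimethyl-9-(2-methylpropoxy)spiro[5.5]undec-8-ene-3,7-dione
Product: 19 (2S,3R,6R)-2-chloro-3-hydroxy-3,11,11-trimethyl-9-(2-methylpropoxy)spiro[5.5]undec-8-en-7-one
Conditions: MeMgBr, CeCl3, THF, −78 °C
Reagents that add atoms: methylmagnesium bromide, C[Mg]Br
Why: The organocerium reagent adds to the activated α-chloro ketone without enolising it (no Favorskii pathway) and leaves the hindered vinylogous ester carbonyl at C7 untouched at −78 °C (chemoselective 1,2-addition). Methyl should enter equatorially, away from the C2–Cl dipole (Cornforth-type, the usual course of methyl-metal reagents on cyclohexanones), which places OH axial and cis to chlorine (3R); the cis alkoxide cannot close to an epoxide.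

Step 12
Reactants: 19 (2S,3R,6R)-2-chloro-3-hydroxy-3,11,11-trimethyl-9-(2-methylpropoxy)spiro[5.5]undec-8-en-7-one
Product: 21 (2S,3R,6R)-2-chloro-3-hydroxy-3,11,11-trimethyl-7-[(trimethylsilyl)methyl]spiro[5.5]undec-7-en-9-one, via tertiary carbinol adduct 20 (not isolated)
Conditions: Me3SiCH2Li (3 equiv), CeCl3, THF, −78 → 0 °C; then 1 M HCl, THF, 0 °C
Reagents that add atoms: (trimethylsilyl)methyllithium, [Li]C[Si](C)(C)C; water, O
Why: Stork–Danheiser 1,3-carbonyl transposition: the weakly basic cerium reagent adds to the hindered C7 carbonyl, and dilute acid ionises the tertiary allylic alcohol to the alkoxy-stabilised allyl cation, which water captures at C9 with loss of isobutanol. The charge lies mainly on the oxocarbenium carbon, so capture by water should outrun β-silyl elimination, as in the known preparation of 3-(silylmethyl)cycloalkenones from 3-alkoxy enones.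

Step 13
Reactants: 21 (2S,3R,6R)-2-chloro-3-hydroxy-3,11,11-trimethyl-7-[(trimethylsilyl)methyl]spiro[5.5]undec-7-en-9-one
Product: 24 (2S,3R,6S)-10-bromo-2-chloro-3-hydroxy-3,11,11-trimethyl-7-[(trimethylsilyl)methyl]spiro[5.5]undec-7-en-9-one (both C10 epimers), via bis-silyl dienol ether 22 (not isolated), via silyl-protected bromo enone 23 (not isolated)
Conditions: LiN(iPr)2 (2.2 equiv), Me3SiCl, THF, −78 °C; then NBS, −78 → 0 °C; then citric acid, MeOH, 0 °C
Reagents that add atoms: N-bromosuccinimide, O=C1CCC(=O)N1Br
Why: Kinetic α′-deprotonation of the enone at C10 (the isophorone pattern), trapping as the silyl dienol ether and bromination with NBS at the enol ether terminus give the α′-bromo enone (α-bromination through a silyl enol ether); mild methanolysis frees the C3 oxygen. The C10 configuration is not controlled here and remains labile, which step 14 uses.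

Step 14
Reactants: 24 (2S,3R,6S)-10-bromo-2-chloro-3-hydroxy-3,11,11-trimethyl-7-[(trimethylsilyl)methyl]spiro[5.5]undec-7-en-9-one (both C10 epimers)
Product: 25 (2S,3R,6S,9R,10S)-10-bromo-2-chloro-3,11,11-trimethyl-7-[(trimethylsilyl)methyl]spiro[5.5]undec-7-ene-3,9-diol
Conditions: RuCl[(S,S)-TsDPEN](p-cymene) (2 mol%), HCO2H/Et3N (1:1), CH2Cl2, 25 °C
Reagents that add atoms: none
Why: Asymmetric transfer hydrogenation with dynamic kinetic resolution: Et3N epimerises C10 through the bromo dienol (C8 is sp2, so nothing else can enolise) while the catalyst reduces one epimer only, hydride arriving anti to bromine to give the cis bromohydrin. With the alkenyl group in the place of the aryl group of the usual model, the (S,S) catalyst should give 9R and therefore 10S; outer-sphere hydride transfer is C=O selective and C7 is fully substituted, so conjugate reduction is not expected.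

Step 15
Reactants: 25 (2S,3R,6S,9R,10S)-10-bromo-2-chloro-3,11,11-trimethyl-7-[(trimethylsilyl)methyl]spiro[5.5]undec-7-ene-3,9-diol
Product: 26 (2S,3R,6S,10S)-10-bromo-2-chloro-3-hydroxy-3,11,11-trimethyl-7-[(trimethylsilyl)methyl]spiro[5.5]undec-7-en-9-one
Conditions: Dess–Martin periodinane, NaHCO3, CH2Cl2, 0 °C
Reagents that add atoms: none
Why: Dess–Martin oxidation of the allylic alcohol under buffered, non-enolising conditions returns the enone as a single C10 epimer; C9 served only as the handle for the resolution and is set again in step 17.

Step 16
Reactants: 26 (2S,3R,6S,10S)-10-bromo-2-chloro-3-hydroxy-3,11,11-trimethyl-7-[(trimethylsilyl)methyl]spiro[5.5]undec-7-en-9-one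
Product: 27 (2S,3R,6S,10S)-10-bromo-2-chloro-3-hydroxy-3,11,11-trimethyl-7-methylidenespiro[5.5]undecan-9-one
Conditions: Bu4NF, AcOH (1:1), THF, −78 → −20 °C
Reagents that add atoms: none
Why: Fluoride attacks silicon of the vinylogous α-silyl ketone and releases the extended dienolate (or dienol) ending at C14, which acetic acid protonates kinetically at the α-carbon C8 (deconjugative protonation of a dienolate), so the exocyclic C7=C14 bond forms regiospecifically. The buffer keeps the medium too weakly basic to deprotonate C10.

Step 17
Reactants: 27 (2S,3R,6S,10S)-10-bromo-2-chloro-3-hydroxy-3,11,11-trimethyl-7-methylidenespiro[5.5]undecan-9-one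
Product: 28 (2S,3R,6S,9R,10S)-10-bromo-2-chloro-3,11,11-trimethyl-7-methylidenespiro[5.5]undecane-3,9-diol
Conditions: LiBH(s-Bu)3, THF, −78 °C
Reagents that add atoms: none
Why: The bulky borohydride attacks the ketone from the equatorial direction, which the axial C11 methyl also enforces, giving the axial alcohol cis to the equatorial bromine (9R). At −78 °C the reagent should neither isomerise the β,γ-alkene nor displace the neopentyl bromide, and the cis alkoxide cannot form an epoxide.

## Compound list

1 | dimedone (5,5-dimethylcyclohexane-1,3-dione) | CC1(C)CC(=O)CC(=O)C1 | starting material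
2 | 5,5-dimethyl-3-(2-methylpropoxy)cyclohex-2-en-1-one | CC(C)COC1=CC(=O)CC(C)(C)C1 | intermediate
3 | benzyl chloromethyl ether | ClCOCc1ccccc1 | starting material
4 | rac-6-[(benzyloxy)methyl]-5,5-dimethyl-3-(2-methylpropoxy)cyclohex-2-en-1-one | CC(C)COC1=CC(=O)C(COCc2ccccc2)C(C)(C)C1 | intermediate
5 | allyl chloroformate | C=CCOC(Cl)=O | starting material
6 | allyl 2-[(benzyloxy)methyl]-3,3-dimethyl-5-(2-methylpropoxy)cyclohexa-1,5-dien-1-yl carbonate | CC(C)COC1=CC(OC(=O)OCC=C)=C(COCc2ccccc2)C(C)(C)C1 | intermediate
7 | (6R)-6-[(benzyloxy)methyl]-5,5-dimethyl-3-(2-methylpropoxy)-6-(prop-2-en-1-yl)cyclohex-2-en-1-one | CC(C)COC1=CC(=O)[C@@](CC=C)(COCc2ccccc2)C(C)(C)C1 | intermediate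
8 | (6R)-6-[(benzyloxy)methyl]-5,5-dimethyl-3-(2-methylpropoxy)-6-(2-oxopropyl)cyclohex-2-en-1-one | CC(C)COC1=CC(=O)[C@@](CC(C)=O)(COCc2ccccc2)C(C)(C)C1 | intermediate
9 | (6R)-6-(hydroxymethyl)-5,5-dimethyl-3-(2-methylpropoxy)-6-(2-oxopropyl)cyclohex-2-en-1-one | CC(C)COC1=CC(=O)[C@@](CC(C)=O)(CO)C(C)(C)C1 | intermediate
10 | (1R)-2,2-dimethyl-4-(2-methylpropoxy)-6-oxo-1-(2-oxopropyl)cyclohex-4-ene-1-carbaldehyde | CC(C)COC1=CC(=O)[C@@](CC(C)=O)(C=O)C(C)(C)C1 | intermediate
11 | (5S)-10,10-dimethyl-8-(2-methylpropoxy)spiro[4.5]deca-3,7-diene-2,6-dione | CC(C)COC1=CC(=O)[C@@]2(C=CC(=O)C2)C(C)(C)C1 | intermediate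
12 | (5R)-2-[(tert-butyldimethylsilyl)oxy]-10,10-dimethyl-8-(2-methylpropoxy)spiro[4.5]deca-1,3,7-trien-6-one | CC(C)COC1=CC(=O)[C@@]2(C=CC(O[Si](C)(C)C(C)(C)C)=C2)C(C)(C)C1 | intermediate
13 | chloroform | ClC(Cl)Cl | starting material
14 | 6,6-dichloro-1-silyloxybicyclo[3.1.0]hex-2-ene adduct of 12 (CCl2 across C1 and C3, cis-fused, both faces; C6 as in 12) | CC(C)COC1=CC(=O)[C@@]2(C=CC3(O[Si](C)(C)C(C)(C)C)C2C3(Cl)Cl)C(C)(C)C1 | intermediate
15 | (6R)-2-chloro-11,11-dimethyl-9-(2-methylpropoxy)spiro[5.5]undeca-1,4,8-triene-3,7-dione | CC(C)COC1=CC(=O)[C@@]2(C=CC(=O)C(Cl)=C2)C(C)(C)C1 | intermediate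
16 | (6R)-2-chloro-11,11-dimethyl-9-(2-methylpropoxy)spiro[5.5]undeca-1,8-diene-3,7-dione | CC(C)COC1=CC(=O)[C@@]2(CCC(=O)C(Cl)=C2)C(C)(C)C1 | intermediate
17 | (6R)-2-chloro-11,11-dimethyl-9-(2-methylpropoxy)-3-[(triethylsilyl)oxy]spiro[5.5]undeca-2,8-dien-7-one | CC(C)COC1=CC(=O)[C@@]2(CCC(O[Si](CC)(CC)CC)=C(Cl)C2)C(C)(C)C1 | intermediate
18 | (2S,6R)-2-chloro-11,11-dimethyl-9-(2-methylpropoxy)spiro[5.5]undec-8-ene-3,7-dione | CC(C)COC1=CC(=O)[C@@]2(CCC(=O)[C@@H](Cl)C2)C(C)(C)C1 | intermediate
19 | (2S,3R,6R)-2-chloro-3-hydroxy-3,11,11-trimethyl-9-(2-methylpropoxy)spiro[5.5]undec-8-en-7-one | CC(C)COC1=CC(=O)[C@@]2(CC[C@@](C)(O)[C@@H](Cl)C2)C(C)(C)C1 | intermediate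
20 | C7 adduct of 19: 7-hydroxy-7-[(trimethylsilyl)methyl] enol ether, both C7 epimers, other centres as in 19 | CC(C)COC1=CC(O)(C[Si](C)(C)C)[C@@]2(CC[C@@](C)(O)[C@@H](Cl)C2)C(C)(C)C1 | intermediate
21 | (2S,3R,6R)-2-chloro-3-hydroxy-3,11,11-trimethyl-7-[(trimethylsilyl)methyl]spiro[5.5]undec-7-en-9-one | C[Si](C)(C)CC1=CC(=O)CC(C)(C)[C@]12CC[C@@](C)(O)[C@@H](Cl)C2 | intermediate
22 | 21 as its C9–C10 trimethylsilyl dienol ether and C3 trimethylsilyl ether | C[Si](C)(C)CC1=CC(O[Si](C)(C)C)=CC(C)(C)[C@]12CC[C@@](C)(O[Si](C)(C)C)[C@@H](Cl)C2 | intermediate
23 | C3 trimethylsilyl ether of 24 (both C10 epimers) | C[Si](C)(C)CC1=CC(=O)C(Br)C(C)(C)[C@]12CC[C@@](C)(O[Si](C)(C)C)[C@@H](Cl)C2 | intermediate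
24 | (2S,3R,6S)-10-bromo-2-chloro-3-hydroxy-3,11,11-trimethyl-7-[(trimethylsilyl)methyl]spiro[5.5]undec-7-en-9-one, both C10 epimers | C[Si](C)(C)CC1=CC(=O)C(Br)C(C)(C)[C@]12CC[C@@](C)(O)[C@@H](Cl)C2 | intermediate
25 | (2S,3R,6S,9R,10S)-10-bromo-2-chloro-3,11,11-trimethyl-7-[(trimethylsilyl)methyl]spiro[5.5]undec-7-ene-3,9-diol | C[Si](C)(C)CC1=C[C@@H](O)[C@@H](Br)C(C)(C)[C@]12CC[C@@](C)(O)[C@@H](Cl)C2 | intermediate
26 | (2S,3R,6S,10S)-10-bromo-2-chloro-3-hydroxy-3,11,11-trimethyl-7-[(trimethylsilyl)methyl]spiro[5.5]undec-7-en-9-one | C[Si](C)(C)CC1=CC(=O)[C@@H](Br)C(C)(C)[C@]12CC[C@@](C)(O)[C@@H](Cl)C2 | intermediate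
27 | (2S,3R,6S,10S)-10-bromo-2-chloro-3-hydroxy-3,11,11-trimethyl-7-methylidenespiro[5.5]undecan-9-one | C=C1CC(=O)[C@@H](Br)C(C)(C)[C@]12CC[C@@](C)(O)[C@@H](Cl)C2 | intermediate
28 | (2S,3R,6S,9R,10S)-10-bromo-2-chloro-3,11,11-trimethyl-7-methylidenespiro[5.5]undecane-3,9-diol | C=C1C[C@@H](O)[C@@H](Br)C(C)(C)[C@]12CC[C@@](C)(O)[C@@H](Cl)C2 | target

## Step count and least certain steps

Total: 17 steps. Longest linear sequence: 17 steps, from 1.

Step 9 (key step). The likely failures are attack of tert-butoxide on silicon, or on the C7 carbonyl of the product with aromatisation-driven cleavage of the C6–C7 bond; cyclopropanation at C4=C5; and sigmatropic acyl migration in the diene if it warms. Fallback: the order of reduction and ring enlargement is exchanged. Starting from 12, the C4=C5 bond is hydrogenated first (H2, RhCl(PPh3)3, PhH), which leaves the enol ether regiodefined as (5R)-2-[(tert-butyldimethylsilyl)oxy]-10,10-dimethyl-8-(2-methylpropoxy)spiro[4.5]deca-1,7-dien-6-one F1. This simple cyclopentanone silyl enol ether is then treated with dichlorocarbene under neutral thermal conditions (Cl3CCO2Na, DME, reflux), the classical substrate class for this ring expansion. The product is 16, which enters the hydrosilylation stage of step 10; the base-sensitive dienone is never formed.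

Step 11. The likely failure is poor facial selectivity (competing axial attack), because the locked equatorial chlorine cannot take up the anti orientation that normally steers additions to 2-chloro ketones. Fallback: starting from 18, the ketone is methylenated with Cp2TiMe2 (PhMe, 65 °C) to (2S,6R)-2-chloro-11,11-dimethyl-3-methylidene-9-(2-methylpropoxy)spiro[5.5]undec-8-en-7-one F2. Oxymercuration–demercuration (Hg(OAc)2, THF/H2O; NaBH4) then hydrates the exocyclic alkene in the Markovnikov sense, with water expected to be delivered axially. The sequence returns to the route at 19.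

Step 14. The likely failures are epimerisation at C10 slower than reduction of the mismatched epimer (loss of selectivity), partial desilylation by formate, or slow turnover on the hindered ketone. Fallback: starting from 24, a non-dynamic catalyst-controlled reduction is used (2-methyl-CBS-oxazaborolidine, the enantiomer that gives 9R, with catecholborane, PhMe, −40 °C). The 10S epimer gives 25 and the 10R epimer gives the trans isomer (2S,3R,6S,9R,10R)-10-bromo-2-chloro-3,11,11-trimethyl-7-[(trimethylsilyl)methyl]spiro[5.5]undec-7-ene-3,9-diol F3. As cis and trans bromohydrins the two should separate by chromatography. F3 is re-oxidised (Dess–Martin periodinane) and equilibrated with Et3N back to 24 for recycling. The route is rejoined at 25.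

Step 16. The likely failures are protonation of the dienolate at C14 instead of C8 (return to a conjugated 7-methyl enone), epimerisation at C10 by insufficiently buffered fluoride, or intramolecular displacement of bromide by the dienolate. Fallback: starting from 25, steps 15 to 17 are replaced by electrophilic protodesilylation of the allylsilane (CF3CO2H, CH2Cl2, −40 °C). The proton adds to C8 and the β-silyl cation at C7 loses silicon, giving 28 directly. This is not the first choice because ionisation of the allylic C9 hydroxyl with 1,4-elimination to a diene competes in this substrate class.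

## Further compounds

F1 | step 9 | (5R)-2-[(tert-butyldimethylsilyl)oxy]-10,10-dimethyl-8-(2-methylpropoxy)spiro[4.5]deca-1,7-dien-6-one | CC(C)COC1=CC(=O)[C@@]2(CCC(O[Si](C)(C)C(C)(C)C)=C2)C(C)(C)C1
F2 | step 11 | (2S,6R)-2-chloro-11,11-dimethyl-3-methylidene-9-(2-methylpropoxy)spiro[5.5]undec-8-en-7-one | CC(C)COC1=CC(=O)[C@@]2(CCC(=C)[C@@H](Cl)C2)C(C)(C)C1
F3 | step 14 | (2S,3R,6S,9R,10R)-10-bromo-2-chloro-3,11,11-trimethyl-7-[(trimethylsilyl)methyl]spiro[5.5]undec-7-ene-3,9-diol | C[Si](C)(C)CC1=C[C@@H](O)[C@H](Br)C(C)(C)[C@]12CC[C@@](C)(O)[C@@H](Cl)C2
F0 | step 16 | none | none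
A1 | alternative 1 | (9R,10S)-10-bromo-9-[(tert-butyldimethylsilyl)oxy]-11,11-dimethyl-7-methylidenespiro[5.5]undecan-3-one ethylene ketal | C=C1C[C@@H](O[Si](C)(C)C(C)(C)C)[C@@H](Br)C(C)(C)C12CCC3(CC2)OCCO3
A2 | alternative 1 | (3R,4R)-3-bromo-4-[(tert-butyldimethylsilyl)oxy]-6-(1,4-dioxaspiro[4.5]decan-8-ylidene)-2-methyl-7-(trimethylsilyl)heptan-2-ol | C[Si](C)(C)CC(C[C@@H](O[Si](C)(C)C(C)(C)C)[C@@H](Br)C(C)(C)O)=C1CCC2(CC1)OCCO2
A3 | alternative 2 | (2S,3R,6R)-2-chloro-3,11,11-trimethyl-9-(2-methylpropoxy)-3-[(triethylsilyl)oxy]spiro[5.5]undec-8-en-7-one | CC(C)COC1=CC(=O)[C@@]2(CC[C@@](C)(O[Si](CC)(CC)CC)[C@@H](Cl)C2)C(C)(C)C1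
A4 | alternative 2 | 6-[(3R,4S)-4-chloro-3-methyl-5-(tosyloxy)-3-[(triethylsilyl)oxy]pentyl]-5,5-dimethyl-3-(2-methylpropoxy)cyclohex-2-en-1-one | CC(C)COC1=CC(=O)C(CC[C@@](C)(O[Si](CC)(CC)CC)[C@@H](Cl)COS(=O)(=O)c2ccc(C)cc2)C(C)(C)C1
A5 | alternative 3 | spiro-fused 5,5-dimethylcyclohexane-1,3-dione (C7 and C9 carbonyls) with ring B as its C3 ethylene ketal | O=C1CC(=O)C2(CCC3(CC2)OCCO3)C(C)(C)C1
A6 | alternative 3 | 2-acetyl-3,3-dimethyl spirocyclobutanone (ring carbonyl C7, spiro carbon C6) with ring B as its C3 ethylene ketal | CC(=O)C1C(=O)C2(CCC3(CC2)OCCO3)C1(C)C
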